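The synthesis rests on one disconnection: the bond between C3 of the oxolanone ring and the 3,4-dihydroxyphenyl ring it carries. The key step exploits that C3 lies α to C2. With C2 raised to the ketone level and the lactone carbon C5 masked as a nitrile, C3 is the acidic CH2 of an acyclic α-keto ester, which palladium catalysis arylates with a protected 4-bromocatechol. This joins both halves and leaves C3 enolizable on purpose. A dynamic kinetic transfer hydrogenation then sets C2 and C3 together, and a Pinner closure gives the cis lactone. The slim nitrile makes the required (Z)-benzylidene geometry the stable one in the open-chain precursor.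

Key step: step 6

Remark: the ligand of step 7 is used as the enantiomer that delivers the (2S)-alcohol.

Step 1
Reactants: 1 3,4-bis(benzyloxy)benzaldehyde; 2 acrylonitrile
Product: 3 rac-2-{[3,4-bis(benzyloxy)phenyl](hydroxy)methyl}prop-2-enenitrile
Conditions: DABCO (1 equiv), acrylonitrile (5 equiv), MeOH (cat.), rt, several days
Reagents that add atoms: none
Why: Morita–Baylis–Hillman reaction, in which DABCO adds to acrylonitrile, the α-cyano carbanion attacks the aldehyde and DABCO is expelled; the electron-rich aldehyde is slow but acrylonitrile is the most reactive common partner, and the racemic carbinol center is removed in step 4.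

Step 2
Reactants: 3 rac-2-{[3,4-bis(benzyloxy)phenyl](hydroxy)methyl}prop-2-enenitrile
Product: 4 rac-1-[3,4-bis(benzyloxy)phenyl]-2-cyanoprop-2-en-1-yl acetate
Conditions: Ac2O, pyridine, DMAP (cat.), CH2Cl2, 0 °C
Reagents that add atoms: acetic anhydride, CC(=O)OC(C)=O
Why: Standard O-acetylation turns the allylic hydroxyl into the leaving group needed for the SN2′ step.

Step 3
Reactants: 5 methyl 2,2-dimethoxyacetate; 6 propane-1,3-dithiol
Product: 7 methyl 1,3-dithiane-2-carboxylate
Conditions: BF3·OEt2, CHCl3, reflux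
Reagents that add atoms: none
Why: Lewis-acid-catalysed transthioacetalization of the dimethyl acetal gives the cyclic dithioacetal, a glyoxylate acyl-anion equivalent.

Step 4
Reactants: 7 methyl 1,3-dithiane-2-carboxylate; 4 rac-1-[3,4-bis(benzyloxy)phenyl]-2-cyanoprop-2-en-1-yl acetate
Product: 9 methyl 2-{(2Z)-3-[3,4-bis(benzyloxy)phenyl]-2-cyanoprop-2-en-1-yl}-1,3-dithiane-2-carboxylate, via sodium dithianide 8 (not isolated)
Conditions: NaH (1.1 equiv), THF–DMF, 0 °C; then 4, 0 °C to rt
Reagents that add atoms: none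
Why: SN2′ substitution of a Morita–Baylis–Hillman acetate (conjugate addition of the stabilized carbanion to the CH2 terminus, then E1cB loss of acetate); in the elimination the aryl group should settle cis to the slim nitrile and away from the bulky dithianylmethyl group, which is the (Z) geometry needed, and any minor (E) isomer is removed by chromatography.

Step 5
Reactants: 9 methyl 2-{(2Z)-3-[3,4-bis(benzyloxy)phenyl]-2-cyanoprop-2-en-1-yl}-1,3-dithiane-2-carboxylate
Product: 10 methyl (4Z)-5-[3,4-bis(benzyloxy)phenyl]-4-cyano-2-oxopent-4-enoate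
Conditions: PhI(OCOCF3)2, MeCN–H2O 9:1, 0 °C
Reagents that add atoms: water, O
Why: Oxidative dithioacetal hydrolysis with a hypervalent iodine reagent unmasks the α-keto ester under mild, non-halogenating conditions that should leave the enolizable CH2, the electron-poor alkene, the nitrile and the benzyl ethers untouched.

Step 6
Reactants: 10 methyl (4Z)-5-[3,4-bis(benzyloxy)phenyl]-4-cyano-2-oxopent-4-enoate; 11 1,2-bis(benzyloxy)-4-bromobenzene
Product: 13 methyl (4Z)-3,5-bis[3,4-bis(benzyloxy)phenyl]-4-cyano-2-oxopent-4-enoate (racemic at C3, keto–enol mixture), via potassium enolate 12 (not isolated)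
Conditions: Pd2(dba)3 (2.5 mol %), t-Bu3P·HBF4 (10 mol %), K3PO4 (3 equiv), toluene, 100 °C
Reagents that add atoms: none
Why: K3PO4 converts the C3 methylene of 10 (α to the 1,2-dicarbonyl and allylic) into enolate 12 while Pd(0)/P(t-Bu)3 inserts into the C–Br bond of 11; ligand exchange gives an arylpalladium enolate and C–C reductive elimination forms the aryl–C3 bond. The closest known reaction type is the palladium-catalysed β-arylation of α-keto ester enolates with aryl bromides, a relative of the Buchwald–Hartwig ketone α-arylation. No ring is closed. The new stereocenter C3 is not controlled here and need not be, because it stays enolizable, which step 7 uses. The step needs α- over γ-selectivity within the dienolate and mono- over diarylation; the γ-carbon already carries an aryl group and α-coupling keeps the cinnamonitrile conjugation, and the product enolate is too hindered and too stabilized to couple again. The (Z) alkene is the more stable isomer (aryl next to the slim nitrile), so reversible enolization should not erode it.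

Step 7
Reactants: 13 methyl (4Z)-3,5-bis[3,4-bis(benzyloxy)phenyl]-4-cyano-2-oxopent-4-enoate
Product: 14 methyl (2S,3R,4Z)-3,5-bis[3,4-bis(benzyloxy)phenyl]-4-cyano-2-hydroxypent-4-enoate
Conditions: [RuCl2(p-cymene)]2 (2 mol %), threo-N-(m-terphenylsulfonyl)-1,2-diphenylethylenediamine (8 mol %, whichever enantiomer gives 2S), HCO2H–Et3N 5:2, DMF, 40 °C
Reagents that add atoms: none
Why: Noyori-type asymmetric transfer hydrogenation run as a dynamic kinetic resolution should reduce only the activated C2 ketone; C3 racemizes fast through the enol under Et3N, the catalyst fixes C2 as S and, as known for β-aryl α-keto esters, should consume the C3 epimer that places the aryl group anti to the incoming hydride, giving the 2,3-syn (2S,3R) alcohol.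

Step 8
Reactants: 14 methyl (2S,3R,4Z)-3,5-bis[3,4-bis(benzyloxy)phenyl]-4-cyano-2-hydroxypent-4-enoate
Product: 16 methyl (2S,3R,4Z)-3-[3,4-bis(benzyloxy)phenyl]-4-[3,4-bis(benzyloxy)benzylidene]-5-oxooxolane-2-carboxylate, via iminolactone hydrochloride 15 (not isolated)
Conditions: HCl (4 M in 1,4-dioxane, 5 equiv), CH2Cl2, 0 °C to rt; then THF–H2O, rt
Reagents that add atoms: water, O
Why: Intramolecular Pinner reaction, in which the protonated nitrile is captured by the C2 hydroxyl (5-exo-dig) to give cyclic imidate salt 15, which water hydrolyses to the lactone; the C2–O bond is never broken, so the syn alcohol gives the cis lactone, and the (Z) geometry set at the nitrile stage is carried over.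

Step 9
Reactants: 16 methyl (2S,3R,4Z)-3-[3,4-bis(benzyloxy)phenyl]-4-[3,4-bis(benzyloxy)benzylidene]-5-oxooxolane-2-carboxylate
Product: 17 methyl (2S,3R,4Z)-3-(3,4-dihydroxyphenyl)-4-[(3,4-dihydroxyphenyl)methylidene]-5-oxooxolane-2-carboxylate
Conditions: BCl3 (1 M in CH2Cl2, 8 equiv), pentamethylbenzene (12 equiv), CH2Cl2, −78 °C; MeOH quench
Reagents that add atoms: none
Why: Lewis-acid debenzylation of aryl benzyl ethers with pentamethylbenzene as a non-basic benzyl cation scavenger works at −78 °C without base or hydrogen, so the methyl ester, the lactone, the (Z) alkene and the epimerizable C2 and C3 centers should survive.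

Compound list
1 | 3,4-bis(benzyloxy)benzaldehyde | O=Cc1ccc(OCc2ccccc2)c(OCc2ccccc2)c1 | starting material
2 | acrylonitrile | C=CC#N | starting material
3 | rac-2-{[3,4-bis(benzyloxy)phenyl](hydroxy)methyl}prop-2-enenitrile | N#CC(=C)C(O)c1ccc(OCc2ccccc2)c(OCc2ccccc2)c1 | intermediate
4 | rac-1-[3,4-bis(benzyloxy)phenyl]-2-cyanoprop-2-en-1-yl acetate | CC(=O)OC(C(=C)C#N)c1ccc(OCc2ccccc2)c(OCc2ccccc2)c1 | intermediate
5 | methyl 2,2-dimethoxyacetate | COC(OC)C(=O)OC | starting material
6 | propane-1,3-dithiol | SCCCS | starting material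
7 | methyl 1,3-dithiane-2-carboxylate | COC(=O)C1SCCCS1 | intermediate
8 | sodium 2-(methoxycarbonyl)-1,3-dithian-2-ide (not isolated) | [Na+].COC(=O)[C-]1SCCCS1 | intermediate
9 | methyl 2-{(2Z)-3-[3,4-bis(benzyloxy)phenyl]-2-cyanoprop-2-en-1-yl}-1,3-dithiane-2-carboxylate | COC(=O)C1(C/C(C#N)=C/c2ccc(OCc3ccccc3)c(OCc3ccccc3)c2)SCCCS1 | intermediate
10 | methyl (4Z)-5-[3,4-bis(benzyloxy)phenyl]-4-cyano-2-oxopent-4-enoate | COC(=O)C(=O)C/C(C#N)=C/c1ccc(OCc2ccccc2)c(OCc2ccccc2)c1 | intermediate
11 | 1,2-bis(benzyloxy)-4-bromobenzene | Brc1ccc(OCc2ccccc2)c(OCc2ccccc2)c1 | starting material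
12 | potassium enolate of 10 (C2–C3 enolate, geometry not defined; not isolated) | [K+].COC(=O)C([O-])=C/C(C#N)=C/c1ccc(OCc2ccccc2)c(OCc2ccccc2)c1 | intermediate
13 | methyl (4Z)-3,5-bis[3,4-bis(benzyloxy)phenyl]-4-cyano-2-oxopent-4-enoate (racemic at C3) | COC(=O)C(=O)C(c1ccc(OCc2ccccc2)c(OCc2ccccc2)c1)/C(C#N)=C/c1ccc(OCc2ccccc2)c(OCc2ccccc2)c1 | intermediate
14 | methyl (2S,3R,4Z)-3,5-bis[3,4-bis(benzyloxy)phenyl]-4-cyano-2-hydroxypent-4-enoate | COC(=O)[C@@H](O)[C@H](c1ccc(OCc2ccccc2)c(OCc2ccccc2)c1)/C(C#N)=C/c1ccc(OCc2ccccc2)c(OCc2ccccc2)c1 | intermediate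
15 | (2S,3R,4Z)-3-[3,4-bis(benzyloxy)phenyl]-4-[3,4-bis(benzyloxy)benzylidene]-2-(methoxycarbonyl)oxolan-5-iminium chloride (not isolated) | [Cl-].COC(=O)[C@H]1OC(=[NH2+])/C(=C\c2ccc(OCc3ccccc3)c(OCc3ccccc3)c2)[C@H]1c1ccc(OCc2ccccc2)c(OCc2ccccc2)c1 | intermediate
16 | methyl (2S,3R,4Z)-3-[3,4-bis(benzyloxy)phenyl]-4-[3,4-bis(benzyloxy)benzylidene]-5-oxooxolane-2-carboxylate | COC(=O)[C@H]1OC(=O)/C(=C\c2ccc(OCc3ccccc3)c(OCc3ccccc3)c2)[C@H]1c1ccc(OCc2ccccc2)c(OCc2ccccc2)c1 | intermediate
17 | methyl (2S,3R,4Z)-3-(3,4-dihydroxyphenyl)-4-[(3,4-dihydroxyphenyl)methylidene]-5-oxooxolane-2-carboxylate (2,3-cis) | COC(=O)[C@H]1OC(=O)/C(=C\c2ccc(O)c(O)c2)[C@H]1c1ccc(O)c(O)c1 | target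

Total step count: 9
Longest linear sequence: 8 steps (1, 2, 4, 5, 6, 7, 8, 9); step 3 is a one-step side branch.

Steps most likely to fail

Step 6. The coupling may go to the γ-carbon of the dienolate, the base may move the alkene into conjugation with the ketone, or the enolate oxygen may cyclize onto the nitrile at 100 °C. The fallback sets out from acetate 4 and forms the aryl–C3 bond by a rhodium-catalysed addition/β-acetoxy elimination with 3,4-bis(benzyloxy)phenylboronic acid ([Rh(cod)OH]2, dioxane–H2O, 50 °C), which should give (2Z)-2-[3,4-bis(benzyloxy)benzyl]-3-[3,4-bis(benzyloxy)phenyl]prop-2-enenitrile F1. Its benzylic and allylic methylene is then deprotonated (LiHMDS, THF, −78 °C) and acylated with dimethyl oxalate in a Claisen condensation, which comes back to the route at 13.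

Step 7. The catalyst may discriminate poorly between the two flat sp2 groups on C3 (aryl against cyanoalkenyl), so that the anti alcohol forms as well or even predominates. The fallback sets out from 13 and uses the anti isomer deliberately: the catalyst enantiomer that fixes C2 as R should give methyl (2R,3R,4Z)-3,5-bis[3,4-bis(benzyloxy)phenyl]-4-cyano-2-hydroxypent-4-enoate F2. Neutral platinum-catalysed nitrile hydration (Pt(II) dimethylphosphinito catalyst, EtOH–H2O, 80 °C) then gives methyl (2R,3R,4Z)-3,5-bis[3,4-bis(benzyloxy)phenyl]-4-carbamoyl-2-hydroxypent-4-enoate F3. An intramolecular Mitsunobu reaction through the amide oxygen (PPh3, DIAD, THF, 0 °C) closes the ring with inversion at C2 to methyl (2S,3R,4Z)-3-[3,4-bis(benzyloxy)phenyl]-4-[3,4-bis(benzyloxy)benzylidene]-5-iminooxolane-2-carboxylate F4. Aqueous HCl converts F4 into 15, where the route is rejoined.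

Step 8. Capture of the conjugated, electron-rich nitrile by the hydroxyl may be slow, and prolonged acid may erode the (Z) geometry or the C2 configuration once the lactone has formed. The fallback sets out from 14 and separates the two events: neutral platinum-catalysed hydration (same catalyst, EtOH–H2O, 80 °C) should give methyl (2S,3R,4Z)-3,5-bis[3,4-bis(benzyloxy)phenyl]-4-carbamoyl-2-hydroxypent-4-enoate F5. Brief treatment with TsOH·H2O (1 equiv, toluene, 50 °C) then lactonizes the γ-hydroxy amide with loss of ammonia and returns to the route at 16.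

Further compounds
F1 | step 6 | (2Z)-2-[3,4-bis(benzyloxy)benzyl]-3-[3,4-bis(benzyloxy)phenyl]prop-2-enenitrile | N#C/C(Cc1ccc(OCc2ccccc2)c(OCc2ccccc2)c1)=C\c1ccc(OCc2ccccc2)c(OCc2ccccc2)c1
F2 | step 7 | methyl (2R,3R,4Z)-3,5-bis[3,4-bis(benzyloxy)phenyl]-4-cyano-2-hydroxypent-4-enoate | COC(=O)[C@H](O)[C@H](c1ccc(OCc2ccccc2)c(OCc2ccccc2)c1)/C(C#N)=C/c1ccc(OCc2ccccc2)c(OCc2ccccc2)c1
F3 | step 7 | methyl (2R,3R,4Z)-3,5-bis[3,4-bis(benzyloxy)phenyl]-4-carbamoyl-2-hydroxypent-4-enoate | COC(=O)[C@H](O)[C@H](c1ccc(OCc2ccccc2)c(OCc2ccccc2)c1)/C(C(N)=O)=C/c1ccc(OCc2ccccc2)c(OCc2ccccc2)c1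
F4 | step 7 | methyl (2S,3R,4Z)-3-[3,4-bis(benzyloxy)phenyl]-4-[3,4-bis(benzyloxy)benzylidene]-5-iminooxolane-2-carboxylate | COC(=O)[C@H]1OC(=N)/C(=C\c2ccc(OCc3ccccc3)c(OCc3ccccc3)c2)[C@H]1c1ccc(OCc2ccccc2)c(OCc2ccccc2)c1
F5 | step 8 | methyl (2S,3R,4Z)-3,5-bis[3,4-bis(benzyloxy)phenyl]-4-carbamoyl-2-hydroxypent-4-enoate | COC(=O)[C@@H](O)[C@H](c1ccc(OCc2ccccc2)c(OCc2ccccc2)c1)/C(C(N)=O)=C/c1ccc(OCc2ccccc2)c(OCc2ccccc2)c1
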